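What is left of the catalyst after the impurity has taken its share is the number to carry.

| setting | larch | birch | elm | south-east | north | north-east | south |
|---|---|---|---|---|---|---|---|
| starting material | 0.076 M | 0.038 M | 0.057 M | 0.076 M | 0.076 M | 0.076 M (fed, over 80 s) | 0.076 M |
| reagent | 0.228 M | 0.228 M | 0.228 M | 0.228 M (fed, over 80 s) | 0.228 M | 0.228 M | 0.228 M (fed, over 8.0 s) |
| free catalyst | 43 µM | 43 µM | 43 µM | 43 µM | 43 µM | 43 µM | 43 µM |
| impurity | 23 µM | 23 µM | 23 µM | 23 µM | 23 µM | 23 µM | 23 µM |
| remark | run made earlier | run made earlier | run made earlier | all else is in the flask from the start; the feed brings no volume worth counting | everything together at the start | all else is in the flask from the start; the feed brings no volume worth counting | all else is in the flask from the start; the feed brings no volume worth counting |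
| time |  |  |  | 2.0 min | 2.0 min | 2.0 min | 2.0 min |

| run | time / s | target / % |
|---|---|---|
| larch | 10.0 | 15.1 |
| larch | 20.0 | 25.0 |
| larch | 40.0 | 40.9 |
| larch | 80.0 | 60.7 |
| birch | 25.0 | 35.7 |
| birch | 50.0 | 52.1 |
| birch | 80.0 | 63.7 |
| birch | 90.0 | 67.1 |
| birch | 120 | 71.8 |
| elm | 25.0 | 32.6 |
| elm | 50.0 | 49.0 |
| elm | 80.0 | 61.5 |
| elm | 90.0 | 65.0 |
| elm | 120 | 71.9 |

(scatter of a reading: 0.5 percentage points)

- steps under discussion: starting material + catalyst intermediate A <-> catalyst intermediate B; reagent + free catalyst -> catalyst intermediate A; catalyst intermediate B -> free catalyst + target; free catalyst + impurity -> spent catalyst B; reagent + catalyst intermediate A -> spent catalyst A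

1. the flask with the highest amount of target, in percent of the starting material charged ("all alike" if they lie within 1.5 percentage points) (south-east / north / north-east / south / all alike)
2. final target, as a percentage of the starting material charged, in south-east
3. final target, as a percentage of the starting material charged, in north
4. final target, as a percentage of the starting material charged, in north-east
5. final target, as a percentage of the starting material charged, in south

The recipes charge 43 µM of free catalyst and 23 µM of impurity, and in the steps under discussion each impurity turns one free catalyst into spent catalyst B. About half of the charge is therefore lost, and the leftover catalyst, W = 20.0 µM, is the difference between the two charges.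

How hard must W work? In north, clearing 0.076 M of starting material takes 3800 turns per leftover catalyst, or 3.58 in powers of ten. Larch, with the same charges, read 60.7% at 80.0 s, which we reckon as about 2307 turns per leftover catalyst.

Does the size of the charge matter? Birch, with half the starting material, read 63.7% at that time against 60.7% in larch, a gap of 3 percentage points, so we take the decay as close to pseudo-first-order in starting material.

Does the catalyst hold up? In birch, the logarithmic slope of the starting material left reads 0.0118 s⁻¹ between 25.0 s and 50.0 s, but 0.00631 s⁻¹ between 80.0 s and 120 s, about half. We read this as W fading with time. Carrying the later slope forward from larch, we reckon north at 69.5%.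

South's feed lasts 8.0 s of 2.0 min, so we expect it to read like north. South-east's reagent comes in over 80 s, and reagent is what turns catalyst intermediate A into spent catalyst A, so we place south-east above north. North-east brings starting material to a fading catalyst, so we place it well below.

The forecast says south-east, with 77% there, 71% in north, 52% in north-east and 71.5% in south; of north-east it says “starting material arrives late while catalyst decays on the same clock”.

The flasks give 77.0% in south-east, 70.5% in north, 37.6% in north-east and 71.0% in south.

    starting material + catalyst intermediate A ⇌ catalyst intermediate B (K = 18.0 M⁻¹, k = 1700 M⁻¹ s⁻¹)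
    reagent + free catalyst → catalyst intermediate A (k = 5500 M⁻¹ s⁻¹)
    catalyst intermediate B → free catalyst + target (k = 160 s⁻¹)
    free catalyst + impurity → spent catalyst B (k = 3.80 × 10⁵ M⁻¹ s⁻¹)
    reagent + catalyst intermediate A → spent catalyst A (k = 0.0580 M⁻¹ s⁻¹)

North-east, 14 points under the forecast, still holds 62.4% of its starting material at 2.00 min. In south-east at 20.0 min, spent catalyst A holds 46.5% of the catalyst charged, and W is 46.5% of that charge. A neighbour of south-east charged with 26.0 µM of free catalyst has W = 3.00 µM and gives 17.2% of target at 2.00 min.

The earlier runs and the new flask are calculated for an exercise; noise was put on by code.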